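**Plan**
1. Cuts: after N-Boc and the C5′ O-methyl group are removed, ring B′ of the naphthalene (C5′, C6′, C7′, C8′, C8a′, C4a′) is opened at C8′–C7′ and C6′–C5′. Next come the C5–CH2 bond of the resulting diarylmethane, then C1–C8a/C1–N and C4–C4a of the heterocycle.
2. Enabling feature: C8′, the naphthalene end of the biaryl bond, lies para to oxygen-bearing C5′ inside ring B′. C8′ therefore maps onto the benzylic CH2 of an ortho-toluate, C5′ onto its ester carbon, and C6′–C7′ onto a vinyl sulfoxide used as an acetylene equivalent.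
3. Forward, part 1: ring A′ is bought as 3,5-dimethylphenol and turned into methyl 2-methoxy-4,6-dimethylbenzoate. The nitrogen ring is closed by a Pictet–Spengler reaction on a 1-(3,5-dimethoxyphenyl)propan-2-amine and then brominated at C5.
4. Forward, part 2: the halves are joined through an unhindered aryl–CH2 bond (lateral lithiation, zinc, Negishi coupling). Ring B′ closes last, and only its aromatisation turns that bond into the crowded C5–C8′ biaryl bond.
5. Stereochemistry: C3 (S) is bought with N-Boc-L-alaninol, and no bond to it is made or broken afterwards.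

Key step: step 9

Assumption: the SMILES fixes only C3. The rotationally hindered C5–C8′ axis carries no descriptor, so both atropisomers count as the target and no axial control is attempted.

**Step 1**
Reactants: 1 3,5-dimethylphenol
Product: 2 2-hydroxy-4,6-dimethylbenzoic acid
Conditions: K2CO3, CO2 (about 50 bar), 175 °C, autoclave; aq HCl
Reagents that add atoms: carbon dioxide, O=C=O
Why: Kolbe–Schmitt carboxylation (carbonate variant) brings CO2 to a carbon ortho to the phenoxide oxygen; the two ortho sites are equivalent and the para site is shielded by both methyl groups, so one salicylic acid should result.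

**Step 2**
Reactants: 2 2-hydroxy-4,6-dimethylbenzoic acid
Product: 3 methyl 2-methoxy-4,6-dimethylbenzoate
Conditions: MeI (3 equiv), K2CO3, DMF, 40 °C
Reagents that add atoms: iodomethane, CI
Why: Double Williamson-type O-alkylation methylates carboxylate and phenoxide by SN2 on MeI, which sidesteps the hindered carbonyl group that would slow a Fischer esterification.

**Step 3**
Reactants: 4 N-Boc-L-alaninol (tert-butyl N-[(2S)-1-hydroxypropan-2-yl]carbamate)
Product: 6 tert-butyl (2S)-2-methylaziridine-1-carboxylate, via O-tosylate 5 (not isolated)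
Conditions: TsCl, powdered KOH, Et2O, reflux
Reagents that add atoms: none
Why: O-Sulfonylation followed by base-induced 3-exo-tet N-alkylation (Wenker-type aziridine closure) takes place at the primary carbon only, so the stereocentre bought with 4 keeps its S configuration.

**Step 4**
Reactants: 7 1-bromo-3,5-dimethoxybenzene; 6 tert-butyl (2S)-2-methylaziridine-1-carboxylate
Product: 9 tert-butyl N-[(2S)-1-(3,5-dimethoxyphenyl)propan-2-yl]carbamate, via aryl Grignard reagent 8 (not isolated)
Conditions: Mg, THF, reflux; then CuBr·SMe2 (10 mol %), 6, THF, –30 → 0 °C; aq NH4Cl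
Reagents that add atoms: none
Why: Copper-catalysed SN2 opening of a carbamate-activated aziridine by an aryl Grignard reagent occurs at the unsubstituted CH2 (future C4), forms the C4–C4a bond and leaves the C–N bond of the stereocentre intact.

**Step 5**
Reactants: 9 tert-butyl N-[(2S)-1-(3,5-dimethoxyphenyl)propan-2-yl]carbamate
Product: 11 (3S)-6,8-dimethoxy-3-methyl-1,2,3,4-tetrahydroisoquinoline, via amine hydrochloride 10 (not isolated)
Conditions: 4 M HCl in dioxane, rt, concentrate; 37% aq HCHO (1.05 equiv), EtOH–H2O, 60 °C; aq NaOH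
Reagents that add atoms: formaldehyde, C=O
Why: Carbamate acidolysis and Pictet–Spengler cyclisation (6-endo-trig attack of the arene on the N-methyleneiminium ion) close the nitrogen ring at either of the two equivalent positions ortho to the side chain, each activated ortho and para by methoxy groups, while C3 takes part in no bond change.

**Step 6**
Reactants: 11 (3S)-6,8-dimethoxy-3-methyl-1,2,3,4-tetrahydroisoquinoline
Product: 12 tert-butyl (3S)-6,8-dimethoxy-3-methyl-3,4-dihydro-1H-isoquinoline-2-carboxylate
Conditions: Boc2O, CH2Cl2, rt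
Reagents that add atoms: di-tert-butyl dicarbonate, CC(C)(C)OC(=O)OC(=O)OC(C)(C)C
Why: Standard N-acylation of a secondary amine with Boc2O installs a carbamate that tolerates NBS, organozinc and lithium amide reagents.

**Step 7**
Reactants: 12 tert-butyl (3S)-6,8-dimethoxy-3-methyl-3,4-dihydro-1H-isoquinoline-2-carboxylate
Product: 13 tert-butyl (3S)-5-bromo-6,8-dimethoxy-3-methyl-3,4-dihydro-1H-isoquinoline-2-carboxylate
Conditions: NBS (1.0 equiv), MeCN, –20 → 0 °C, dark
Reagents that add atoms: N-bromosuccinimide, O=C1CCC(=O)N1Br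
Why: Electrophilic aromatic bromination should go to C5, para to the C8 methoxy and ortho to the C6 methoxy group, rather than to C7 wedged between two methoxy groups, the pattern known from 3,5-dimethoxytoluene and related 6,8-dioxygenated tetrahydroisoquinolines.

**Step 8**
Reactants: 3 methyl 2-methoxy-4,6-dimethylbenzoate; 13 tert-butyl (3S)-5-bromo-6,8-dimethoxy-3-methyl-3,4-dihydro-1H-isoquinoline-2-carboxylate
Product: 16 tert-butyl (3S)-5-[3-methoxy-2-(methoxycarbonyl)-5-methylbenzyl]-6,8-dimethoxy-3-methyl-3,4-dihydro-1H-isoquinoline-2-carboxylate, via lithiated toluate 14 (not isolated), via benzylic zinc chloride 15 (not isolated)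
Conditions: 3 (1.5 equiv), LiN(i-Pr)2 (1.5 equiv), THF, –78 °C; ZnCl2 (1.6 equiv), –78 °C → rt; 13, Pd(OAc)2 (4 mol %), SPhos (2-dicyclohexylphosphino-2′,6′-dimethoxybiphenyl, 8 mol %), THF, 60 °C
Reagents that add atoms: none
Why: Lateral lithiation of the ortho-toluate (the C6 methyl group is reached through ester coordination and gives an ester-conjugated anion, the para C4 methyl group is not touched at –78 °C), transmetallation to zinc and Negishi coupling under Pd(OAc)2/SPhos, a catalyst established for benzylic zinc halides and di-ortho-substituted electron-rich aryl bromides, should forge the C5–CH2 bond without harm to ester or carbamate.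

**Step 9**
Reactants: 16 tert-butyl (3S)-5-[3-methoxy-2-(methoxycarbonyl)-5-methylbenzyl]-6,8-dimethoxy-3-methyl-3,4-dihydro-1H-isoquinoline-2-carboxylate; 17 phenyl vinyl sulfoxide (racemic)
Product: 21 tert-butyl (3S)-5-(4-hydroxy-5-methoxy-7-methylnaphthalen-1-yl)-6,8-dimethoxy-3-methyl-3,4-dihydro-1H-isoquinoline-2-carboxylate, via lithiated diarylmethane 18 (not isolated), via β-keto sulfoxide 19 (not isolated), via naphthalen-1(4H)-one 20 (not isolated)
Conditions: LiN(i-Pr)2 (1.05 equiv), THF, –78 °C; 17 (1.2 equiv), –78 → 0 °C; aq NH4Cl; crude 19, CaCO3, toluene, 100 °C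
Reagents that add atoms: none
Why: Proposed new method: LiN(i-Pr)2 removes one proton of the doubly benzylic CH2 of 16 to give the ester-conjugated anion 18, which adds through C8′ to the unsubstituted terminus of 17 (C8′–C7′ bond); the resulting α-sulfinyl carbanion attacks the neighbouring methyl ester in a 6-exo-trig Dieckmann closure (C6′–C5′ bond) that makes ring B′, and the expelled methoxide deprotonates β-keto sulfoxide 19, which takes the sequence out of equilibrium. After the quench, heating should bring about the five-centre syn elimination of benzenesulfenic acid, for which only the C7′ hydrogens are available, and 20 then enolises to naphthol 21. The closest known reaction types are the Staunton–Weinreb Michael–Dieckmann annulation of ortho-toluate anions with enones, pyranones and acrylates, the intramolecular carbonyl capture of the carbanion formed when lithium enolates add to aryl vinyl sulfoxides, and the 1-naphthol synthesis in which the eliminable sulfinyl group sits on the toluate; a secondary diarylmethyl toluate anion paired with the parent vinyl sulfoxide is not established, hence the label. No lasting stereocentre is made: the centres at C8′, C6′ and sulfur arise as mixtures and vanish on aromatisation, C3 is a spectator, and the C5–C8′ axis forms without control. The step needs deprotonation at the CH2 and not at the C2′ methyl group (para to the ester) or at C1 beside the carbamate nitrogen, which is secured by the second aryl group, by lithium coordination to the ortho ester and by the inability of an amide base to metallate N-Boc benzylic C–H bonds. Base is held near one equivalent so that none remains to metallate 17 at its α-vinyl position.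

**Step 10**
Reactants: 21 tert-butyl (3S)-5-(4-hydroxy-5-methoxy-7-methylnaphthalen-1-yl)-6,8-dimethoxy-3-methyl-3,4-dihydro-1H-isoquinoline-2-carboxylate
Product: 22 tert-butyl (3S)-5-(4,5-dimethoxy-7-methylnaphthalen-1-yl)-6,8-dimethoxy-3-methyl-3,4-dihydro-1H-isoquinoline-2-carboxylate
Conditions: MeI, Cs2CO3, DMF, rt
Reagents that add atoms: iodomethane, CI
Why: Williamson etherification of the peri-hydrogen-bonded naphthol, for which the caesium phenoxide in DMF is reactive enough and no other acidic site competes.

**Step 11**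
Reactants: 22 tert-butyl (3S)-5-(4,5-dimethoxy-7-methylnaphthalen-1-yl)-6,8-dimethoxy-3-methyl-3,4-dihydro-1H-isoquinoline-2-carboxylate
Product: 23 (3S)-5-(4,5-dimethoxy-7-methylnaphthalen-1-yl)-6,8-dimethoxy-3-methyl-1,2,3,4-tetrahydroisoquinoline (target)
Conditions: 4 M HCl in dioxane, CH2Cl2, 0 °C → rt; aq NaOH
Reagents that add atoms: none
Why: Acidolytic carbamate cleavage (loss of 2-methylpropene and CO2) frees the secondary amine without affecting the aryl methyl ethers or C3.

**Compound list**
1 | 3,5-dimethylphenol | Cc1cc(C)cc(O)c1 | starting material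
2 | 2-hydroxy-4,6-dimethylbenzoic acid | Cc1cc(C)c(C(=O)O)c(O)c1 | intermediate
3 | methyl 2-methoxy-4,6-dimethylbenzoate | COC(=O)c1c(C)cc(C)cc1OC | intermediate
4 | N-Boc-L-alaninol, tert-butyl N-[(2S)-1-hydroxypropan-2-yl]carbamate | C[C@H](NC(=O)OC(C)(C)C)CO | starting material
5 | (2S)-2-[(tert-butoxycarbonyl)amino]propyl 4-methylbenzenesulfonate | C[C@H](NC(=O)OC(C)(C)C)COS(=O)(=O)c1ccc(C)cc1 | intermediate
6 | tert-butyl (2S)-2-methylaziridine-1-carboxylate | C[C@H]1CN1C(=O)OC(C)(C)C | intermediate
7 | 1-bromo-3,5-dimethoxybenzene | COc1cc(Br)cc(OC)c1 | starting material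
8 | (3,5-dimethoxyphenyl)magnesium bromide | COc1cc(OC)cc([Mg]Br)c1 | intermediate
9 | tert-butyl N-[(2S)-1-(3,5-dimethoxyphenyl)propan-2-yl]carbamate | C[C@H](NC(=O)OC(C)(C)C)Cc1cc(OC)cc(OC)c1 | intermediate
10 | (2S)-1-(3,5-dimethoxyphenyl)propan-2-aminium chloride | C[C@H]([NH3+])Cc1cc(OC)cc(OC)c1.[Cl-] | intermediate
11 | (3S)-6,8-dimethoxy-3-methyl-1,2,3,4-tetrahydroisoquinoline | COc1cc(OC)cc2c1CN[C@@H](C)C2 | intermediate
12 | tert-butyl (3S)-6,8-dimethoxy-3-methyl-3,4-dihydro-1H-isoquinoline-2-carboxylate | COc1cc(OC)cc2c1CN(C(=O)OC(C)(C)C)[C@@H](C)C2 | intermediate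
13 | tert-butyl (3S)-5-bromo-6,8-dimethoxy-3-methyl-3,4-dihydro-1H-isoquinoline-2-carboxylate | COc1cc(OC)c(Br)c2c1CN(C(=O)OC(C)(C)C)[C@@H](C)C2 | intermediate
14 | methyl 2-(lithiomethyl)-6-methoxy-4-methylbenzoate | COC(=O)c1c(C[Li])cc(C)cc1OC | intermediate
15 | [3-methoxy-2-(methoxycarbonyl)-5-methylbenzyl]zinc chloride | COC(=O)c1c(C[Zn]Cl)cc(C)cc1OC | intermediate
16 | tert-butyl (3S)-5-[3-methoxy-2-(methoxycarbonyl)-5-methylbenzyl]-6,8-dimethoxy-3-methyl-3,4-dihydro-1H-isoquinoline-2-carboxylate | COC(=O)c1c(OC)cc(C)cc1Cc1c(OC)cc(OC)c2CN(C(=O)OC(C)(C)C)[C@@H](C)Cc12 | intermediate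
17 | phenyl vinyl sulfoxide (racemic) | C=CS(=O)c1ccccc1 | starting material
18 | lithium derivative of 16 at the diarylmethane carbon | COC(=O)c1c(OC)cc(C)cc1C([Li])c1c(OC)cc(OC)c2CN(C(=O)OC(C)(C)C)[C@@H](C)Cc12 | intermediate
19 | tert-butyl (3S)-6,8-dimethoxy-5-[5-methoxy-7-methyl-4-oxo-3-(phenylsulfinyl)-1,2,3,4-tetrahydronaphthalen-1-yl]-3-methyl-3,4-dihydro-1H-isoquinoline-2-carboxylate (mixture at the three new centres) | COc1cc(C)cc2c1C(=O)C(S(=O)c1ccccc1)CC2c1c(OC)cc(OC)c2CN(C(=O)OC(C)(C)C)[C@@H](C)Cc12 | intermediate
20 | tert-butyl (3S)-6,8-dimethoxy-5-(5-methoxy-7-methyl-4-oxo-1,4-dihydronaphthalen-1-yl)-3-methyl-3,4-dihydro-1H-isoquinoline-2-carboxylate | COc1cc(C)cc2c1C(=O)C=CC2c1c(OC)cc(OC)c2CN(C(=O)OC(C)(C)C)[C@@H](C)Cc12 | intermediate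
21 | tert-butyl (3S)-5-(4-hydroxy-5-methoxy-7-methylnaphthalen-1-yl)-6,8-dimethoxy-3-methyl-3,4-dihydro-1H-isoquinoline-2-carboxylate | COc1cc(C)cc2c(-c3c(OC)cc(OC)c4CN(C(=O)OC(C)(C)C)[C@@H](C)Cc34)ccc(O)c12 | intermediate
22 | tert-butyl (3S)-5-(4,5-dimethoxy-7-methylnaphthalen-1-yl)-6,8-dimethoxy-3-methyl-3,4-dihydro-1H-isoquinoline-2-carboxylate | COc1cc(C)cc2c(-c3c(OC)cc(OC)c4CN(C(=O)OC(C)(C)C)[C@@H](C)Cc34)ccc(OC)c12 | intermediate
23 | (3S)-5-(4,5-dimethoxy-7-methylnaphthalen-1-yl)-6,8-dimethoxy-3-methyl-1,2,3,4-tetrahydroisoquinoline | COc1cc(OC)c(-c2ccc(OC)c3c(OC)cc(C)cc23)c2c1CN[C@@H](C)C2 | target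

**Totals**
- Total steps: 11.
- Longest linear sequence: 9 steps (steps 3 to 11, from 4).
- The toluate branch (steps 1 and 2) joins at step 8.

**Steps most likely to fail**

Step 9 (carries the new-method label).
- What may go wrong: conjugate addition of the crowded anion may be slower than anionic oligomerisation of the vinyl sulfoxide.
- Proton transfer from the new C8′–H to the α-sulfinyl carbanion may outrun ring closure.
- Sulfenic acid released on heating may sulfenylate the electron-rich naphthol.
- Fallback: it sets out from 16 and returns at 21, using known chemistry only. Anion 18 is added to allyl acrylate (THF, –78 → 0 °C), the established Michael–Dieckmann reaction of toluate anions with acrylates, to give the allyl β-keto ester F1.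
- Pd(OAc)2 with 1,2-bis(diphenylphosphino)ethane in MeCN at reflux then carries out the Tsuji decarboxylation–dehydrogenation. The allyl ester ionises on zerovalent palladium, CO2 is lost, β-hydride elimination from the palladium enolate gives 20, and 20 enolises to 21.
- The same two ring bonds are formed, but the carbanion is an ester enolate and aromatisation no longer depends on sulfur.

Step 8.
- What may go wrong: oxidative addition to the di-ortho-substituted, electron-rich bromide may be slow enough for the benzylic zinc reagent to homocouple or be protonated. Any metallation at the para methyl group would also be carried into the coupling.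
- Fallback: it reverses the polarity, sets out from 3 and 13 and returns at 16. Lithiated toluate 14 is run into hexachloroethane (THF, –78 °C) to give methyl 2-(chloromethyl)-6-methoxy-4-methylbenzoate F2.
- Bromide 13 undergoes bromine–lithium exchange (n-BuLi, THF, –78 °C) to the 5-lithio tetrahydroisoquinoline F3. This is trapped with 2-isopropoxy-4,4,5,5-tetramethyl-1,3,2-dioxaborolane as the pinacol boronate F4.
- A Suzuki–Miyaura benzylation (Pd(OAc)2, SPhos, K3PO4, toluene–water, 80 °C) joins F2 and F4 to give 16.

Step 7.
- What may go wrong: some attack at C7, or a second bromination of the very electron-rich ring, would erode the regiochemical purity on which the biaryl position depends.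
- Fallback: it sets out from 12 and returns at 13. Exhaustive bromination (NBS, 2.1 equiv, MeCN, rt) gives the 5,7-dibromide F5.
- One equivalent of n-BuLi (THF, –78 °C) should exchange the C7 bromine selectively, because the 7-lithio-5-bromide F6 is held between two coordinating methoxy groups. Aqueous NH4Cl then protonates C7 to leave 13.

**Further compounds**
F1 | step 9 | prop-2-enyl 4-[(3S)-2-(tert-butoxycarbonyl)-6,8-dimethoxy-3-methyl-1,2,3,4-tetrahydroisoquinolin-5-yl]-8-methoxy-6-methyl-1-oxo-1,2,3,4-tetrahydronaphthalene-2-carboxylate | COc1cc(C)cc2c1C(=O)C(C(=O)OCC=C)CC2c1c(OC)cc(OC)c2CN(C(=O)OC(C)(C)C)[C@@H](C)Cc12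
F2 | step 8 | methyl 2-(chloromethyl)-6-methoxy-4-methylbenzoate | COC(=O)c1c(CCl)cc(C)cc1OC
F3 | step 8 | tert-butyl (3S)-5-lithio-6,8-dimethoxy-3-methyl-3,4-dihydro-1H-isoquinoline-2-carboxylate | COc1cc(OC)c([Li])c2c1CN(C(=O)OC(C)(C)C)[C@@H](C)C2
F4 | step 8 | tert-butyl (3S)-6,8-dimethoxy-3-methyl-5-(4,4,5,5-tetramethyl-1,3,2-dioxaborolan-2-yl)-3,4-dihydro-1H-isoquinoline-2-carboxylate | COc1cc(OC)c(B3OC(C)(C)C(C)(C)O3)c2c1CN(C(=O)OC(C)(C)C)[C@@H](C)C2
F5 | step 7 | tert-butyl (3S)-5,7-dibromo-6,8-dimethoxy-3-methyl-3,4-dihydro-1H-isoquinoline-2-carboxylate | COc1c(Br)c(OC)c(Br)c2c1CN(C(=O)OC(C)(C)C)[C@@H](C)C2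
F6 | step 7 | tert-butyl (3S)-5-bromo-7-lithio-6,8-dimethoxy-3-methyl-3,4-dihydro-1H-isoquinoline-2-carboxylate | COc1c([Li])c(OC)c(Br)c2c1CN(C(=O)OC(C)(C)C)[C@@H](C)C2
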